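**Plan**
- Retrosynthesis: the two O–CH3 bonds of a veratrole precursor are cut first, the arene is taken back to its 2,5-dihydro form, and the ring is then opened at C1'–C2' and C5'–C6'.
- Enabling feature: the benzene ring carries oxygen at C3' and C4' and a single alkyl group at C1'. It therefore maps onto symmetric 2,3-dimethoxybuta-1,3-diene (C2'–C5') plus the terminal alkyne of docos-1-yn-7-one (C1', C6', with the whole keto chain), with no regiochemical question.
- The ynone is cut at C7–C8 (C5–C6 of the target chain) into the Weinreb amide of hept-6-ynoic acid and pentadecylmagnesium bromide.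
- Forward order: amide formation, chain joining by Grignard acylation, cobalt-catalysed [4+2] construction of the only ring, DDQ aromatisation, BBr3 demethylation.
- Stereochemistry: the target has no stereocentre and no stereogenic double bond, so nothing has to be controlled.

Key step: step 3

Remark: hept-6-ynoic acid, 1-bromopentadecane and 2,3-dimethoxybuta-1,3-diene are assumed to be purchased; ring atoms are primed (C1' bears the chain, C3' and C4' the oxygens).

Step 1
Reactants: 1 hept-6-ynoic acid
Product: 3 N-methoxy-N-methylhept-6-ynamide, via acyl imidazole 2 (not isolated)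
Conditions: CDI (1,1'-carbonyldiimidazole, 1.1 equiv), CH2Cl2, 0 °C to rt; then MeNH(OMe)·HCl (1.2 equiv), rt
Reagents that add atoms: N,O-dimethylhydroxylamine hydrochloride, CNOC.Cl
Why: CDI activation of the acid gives acyl imidazole 2, which N,O-dimethylhydroxylamine acylates cleanly (Weinreb amide formation), while the terminal alkyne is inert to these conditions.

Step 2
Reactants: 3 N-methoxy-N-methylhept-6-ynamide; 4 1-bromopentadecane
Product: 7 docos-1-yn-7-one, via pentadecylmagnesium bromide 5 (not isolated), via magnesium hemiaminal chelate 6 (not isolated)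
Conditions: 4 (1.6 equiv), Mg, THF, 40 °C; then 3, THF, −20 to 0 °C; 1 M HCl
Reagents that add atoms: none
Why: Weinreb ketone synthesis, in which the five-membered magnesium chelate 6 survives until the acidic quench and so prevents over-addition, while at −20 to 0 °C acyl addition should outrun metalation of the alkyne C–H and any alkynylmagnesium formed by the excess reagent is simply reprotonated on work-up.

Step 3
Reactants: 7 docos-1-yn-7-one; 8 2,3-dimethoxybuta-1,3-diene
Product: 9 1-(4,5-dimethoxycyclohexa-1,4-dien-1-yl)icosan-5-one
Conditions: CoBr2(dppe) (10 mol %; dppe = 1,2-bis(diphenylphosphino)ethane), Zn dust (20 mol %), ZnI2 (20 mol %), 8 (2 equiv), slow addition of 7, CH2Cl2, rt; filtration through basic Al2O3 (pentane/Et2O, 1% Et3N)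
Reagents that add atoms: none
Why: Zinc reduces CoBr2(dppe) to a monovalent cobalt species and ZnI2 strips bromide to free coordination sites, so that the s-cis diene 8 and the alkyne of 7 bind side by side; oxidative cyclisation to a cobaltacycle and reductive elimination then forge C1'–C2' and C5'–C6' and release the catalyst. The closest known reaction type is the cobalt-catalysed neutral Diels–Alder reaction of unactivated terminal alkynes with 2,3-dialkyl- and 2-silyloxybuta-1,3-dienes, a formal [4+2] that heat alone does not deliver for an electron-neutral alkyne. The single six-membered carbocycle closes intermolecularly in [4+2] mode from the four diene carbons (C2'–C5') and the two alkyne carbons (C1', C6') and emerges as the cyclohexa-1,4-diene, the 2,5-dihydro form of the veratrole. No stereocentre is formed. The step needs chemoselectivity for cross-cycloaddition over alkyne cyclotrimerisation, which the two-fold excess of diene and the slow addition of 7 should secure, whereas regioselectivity is not in question because 8 is symmetric about its central bond. The ketone sits five carbons from the alkyne and should remain a spectator, and the acid-labile bis(enol ether) is protected by the basic, anhydrous isolation.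

Step 4
Reactants: 9 1-(4,5-dimethoxycyclohexa-1,4-dien-1-yl)icosan-5-one
Product: 10 1-(3,4-dimethoxyphenyl)icosan-5-one
Conditions: DDQ (1.05 equiv), toluene, 0 °C to rt
Reagents that add atoms: none
Why: Quinone dehydrogenation, in which DDQ abstracts hydride from a doubly allylic ring CH2 to give an oxygen-stabilised cyclohexadienyl cation that loses a proton, so aromatisation should be far faster than any attack on the ketone or on the benzylic position of the product.

Step 5
Reactants: 10 1-(3,4-dimethoxyphenyl)icosan-5-one
Product: 12 1-(3,4-dihydroxyphenyl)icosan-5-one, via cyclic aryl bromoborate 11 (not isolated)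
Conditions: BBr3 (3.5 equiv), CH2Cl2, −78 to 0 °C; then ice-water, degassed work-up
Reagents that add atoms: none
Why: BBr3 aryl methyl ether cleavage, in which boron binds each methoxy oxygen and bromide removes the methyl group by SN2, the resulting cyclic borate 11 being hydrolysed on quench, while the dialkyl ketone only ties up one equivalent of the Lewis acid, which the excess covers.

**Compound list**
1 | hept-6-ynoic acid | C#CCCCCC(=O)O | starting material
2 | 1-(1H-imidazol-1-yl)hept-6-yn-1-one (acyl imidazole) | C#CCCCCC(=O)n1ccnc1 | intermediate (not isolated)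
3 | N-methoxy-N-methylhept-6-ynamide | C#CCCCCC(=O)N(C)OC | intermediate
4 | 1-bromopentadecane | CCCCCCCCCCCCCCCBr | starting material
5 | pentadecylmagnesium bromide | CCCCCCCCCCCCCCC[Mg]Br | intermediate (not isolated)
6 | bromomagnesium 7-[methoxy(methyl)amino]docos-1-yn-7-olate (tetrahedral chelate) | C#CCCCCC(O[Mg]Br)(N(C)OC)CCCCCCCCCCCCCCC | intermediate (not isolated)
7 | docos-1-yn-7-one | C#CCCCCC(=O)CCCCCCCCCCCCCCC | intermediate
8 | 2,3-dimethoxybuta-1,3-diene | C=C(OC)C(OC)=C | starting material
9 | 1-(4,5-dimethoxycyclohexa-1,4-dien-1-yl)icosan-5-one | COC1=C(OC)CC(CCCCC(=O)CCCCCCCCCCCCCCC)=CC1 | intermediate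
10 | 1-(3,4-dimethoxyphenyl)icosan-5-one | COc1ccc(CCCCC(=O)CCCCCCCCCCCCCCC)cc1OC | intermediate
11 | 1-(2-bromo-1,3,2-benzodioxaborol-5-yl)icosan-5-one (drawn without the BBr3 bound to the ketone) | BrB1Oc2ccc(CCCCC(=O)CCCCCCCCCCCCCCC)cc2O1 | intermediate (not isolated)
12 | 1-(3,4-dihydroxyphenyl)icosan-5-one | CCCCCCCCCCCCCCCC(=O)CCCCc1ccc(O)c(O)c1 | target

Total step count: 5. Longest linear sequence: 5 steps (1 → 3 → 7 → 9 → 10 → 12).

**Steps most likely to fail**

Step 3. The electron-rich, doubly oxygenated diene may bind cobalt sluggishly, so that cyclotrimerisation of the alkyne overtakes cross-cycloaddition. The bis(enol ether) may also hydrolyse during isolation. The fallback gives up ring construction and attaches a ready-made veratrole ring by cross-coupling. It sets out from pentadecylmagnesium bromide 5 and comes back at 10. Purchased pent-4-enoic acid would be converted with CDI and MeNH(OMe)·HCl into N-methoxy-N-methylpent-4-enamide F1. Hydroboration of the terminal alkene with 9-BBN-H in THF should give 5-(9-borabicyclo[3.3.1]nonan-9-yl)-N-methoxy-N-methylpentanamide F2. This would be coupled in the same flask with purchased 4-bromo-1,2-dimethoxybenzene (Pd(dppf)Cl2, dppf = 1,1'-bis(diphenylphosphino)ferrocene, aqueous K3PO4, THF/DMF, 60 °C; B-alkyl Suzuki–Miyaura coupling) to give 5-(3,4-dimethoxyphenyl)-N-methoxy-N-methylpentanamide F3. Addition of 5 in THF at 0 °C, through bromomagnesium 1-(3,4-dimethoxyphenyl)-5-[methoxy(methyl)amino]icosan-5-olate F4, and acidic quench should deliver 10, from which step 5 follows unchanged.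

Step 2. The Grignard reagent may metalate the terminal alkyne C–H in competition with acyl addition, which stalls conversion and lets the alkynylmagnesium attack further amide. The fallback replaces uncatalysed addition by a catalytic acyl cross-coupling that is fast at very low temperature. It sets out from acid 1 and comes back at 7. Oxalyl chloride and catalytic DMF in CH2Cl2 should convert 1 into hept-6-ynoyl chloride F5. This would be coupled with 5 under Fe(acac)3 catalysis (3 mol %, THF, −78 °C), conditions under which deprotonation of the alkyne should not compete, to give 7.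

Step 5. Demethylation may stall at the mono-methyl ether stage, the Lewis acid may trigger aldol-type condensation at the ketone, or the free catechol may oxidise during work-up. The fallback carries the two oxygens as silyl ethers through the same cycloaddition, so that no Lewis acid is needed at the end. It sets out from 7 and comes back at 12. Butane-2,3-dione would be bis-silylated (TBSOTf, Et3N, CH2Cl2) to 2,3-bis(tert-butyldimethylsilyloxy)buta-1,3-diene F6. Cycloaddition of F6 with 7 under the conditions of step 3 should give 1-[4,5-bis(tert-butyldimethylsilyloxy)cyclohexa-1,4-dien-1-yl]icosan-5-one F7. DDQ in toluene should aromatise this to 1-[3,4-bis(tert-butyldimethylsilyloxy)phenyl]icosan-5-one F8. Buffered fluoride (TBAF, AcOH, THF, 0 °C) would then release 12.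

**Further compounds**
F1 | step 3 | N-methoxy-N-methylpent-4-enamide | C=CCCC(=O)N(C)OC
F2 | step 3 | 5-(9-borabicyclo[3.3.1]nonan-9-yl)-N-methoxy-N-methylpentanamide | CON(C)C(=O)CCCCB1C2CCCC1CCC2
F3 | step 3 | 5-(3,4-dimethoxyphenyl)-N-methoxy-N-methylpentanamide | COc1ccc(CCCCC(=O)N(C)OC)cc1OC
F4 | step 3 | bromomagnesium 1-(3,4-dimethoxyphenyl)-5-[methoxy(methyl)amino]icosan-5-olate | COc1ccc(CCCCC(O[Mg]Br)(N(C)OC)CCCCCCCCCCCCCCC)cc1OC
F5 | step 2 | hept-6-ynoyl chloride | C#CCCCCC(=O)Cl
F6 | step 5 | 2,3-bis(tert-butyldimethylsilyloxy)buta-1,3-diene | C=C(O[Si](C)(C)C(C)(C)C)C(=C)O[Si](C)(C)C(C)(C)C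
F7 | step 5 | 1-[4,5-bis(tert-butyldimethylsilyloxy)cyclohexa-1,4-dien-1-yl]icosan-5-one | CC(C)(C)[Si](C)(C)OC1=C(O[Si](C)(C)C(C)(C)C)CC(CCCCC(=O)CCCCCCCCCCCCCCC)=CC1
F8 | step 5 | 1-[3,4-bis(tert-butyldimethylsilyloxy)phenyl]icosan-5-one | CC(C)(C)[Si](C)(C)Oc1ccc(CCCCC(=O)CCCCCCCCCCCCCCC)cc1O[Si](C)(C)C(C)(C)C
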